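## Structural features

Labdane numbering is used throughout: C1–C10 for the decalin, C11–C16 for the chain on C9, C17 for the methyl on C8, and C20 for the methyl on C10.

- The target is a tricyclic C20 bromo-diterpenoid. A trans-fused decalin (ring A: C1–C5, C10; ring B: C5–C10) carries an eight-membered cyclic ether (ring C: C8, C9, C11, C12, C13, C14, C15 and the ether oxygen) fused across C8–C9. Ring C holds a cis-13,14-epoxide with a methyl on C13.
- There are seven stereocentres. C5, C10, C9 and C8 are contiguous along ring B (5α-H, 10β-CH3, 9α-H, 8α-O with 8β-CH3). C3 (equatorial β-Br) sits next to the C4 gem-dimethyl group. C13 and C14 (R,S) lie on the far side of ring C.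
- The fragile groups are the secondary bromide on a neopentyl carbon (E2 to the 2-ene, methyl shift on ionisation), the acid-labile trisubstituted epoxide, and the tertiary C8 ether.
- The real difficulty is threefold: the quaternary C10 beside the fully substituted C8 and the stereogenic C9; a bromide that can only be placed by inversion at a hindered carbon; and facial control of an epoxide on a medium ring.
- The key step exploits the methyl pattern. The C10 methyl, the C8 methyl and the C4 gem-dimethyl group are exactly the substituents of 2,6-dimethylbenzoquinone (C5–C10) joined to 4-methylpenta-1,3-diene (C1–C4). One [4+2] addition therefore makes ring A, the C1–C10 and C4–C5 bonds and the quaternary centre.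
- The adduct leaves carbonyls at C6 and C9 and alkenes at C7=C8 and C2=C3. These are the handles for the chain, the 8α-oxygen and the C3 substituent.

## Logic of the disconnections

22 to 21: the C13–O and C14–O bonds of the oxirane are cut. The epoxide is the most acid-sensitive group and is best added last. Two stereocentres disappear. The forward step needs a peracid to attack only the outer face of the ring C alkene.

21 to 20: the C3–Br bond is replaced by a C3–O bond of opposite configuration. An equatorial bromide on this carbon is reachable only by inversion of an axial alcohol. The forward step needs substitution at a neopentyl carbon to outrun elimination.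

20 to 19: the O–Si bond at C3 is restored. The C3 hydroxyl must be masked while the C8 hydroxyl is alkylated. The forward step is a fluoride desilylation of a hindered ether.

19 to 18: the C13=C14 bond is cut. Ring C opens to two terminal alkenes on neighbouring, equatorial positions of ring B. The forward step is an eight-membered ring closure that forms a trisubstituted alkene.

18 to 17: the O–C15 bond is cut, removing a three-carbon allyl unit. The forward step is alkylation of a hindered tertiary alkoxide.

17 to 16: the C13=C16 bond is traded for C13=O. The forward step is a methylenation of a methyl ketone next to a free tertiary alcohol.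

16 to 15: the C13 carbonyl is masked as a cyclic ketal. The forward step is a mild hydrolysis that must leave the silyl ether intact.

15 to 14: the O–Si bond at C3 is cut. The forward step must silylate the secondary hydroxyl and not the tertiary one.

14 to 13: the C2–H and C7–H bonds are cut and the C3–O and C8–O bonds become parts of two oxiranes. Both hydroxyls then stem from one reagent. The forward step needs hydride to open the ring A oxirane diaxially at C2 and the ring B oxirane at the less substituted C7.

13 to 12: the four C–O bonds of the two oxiranes are cut, giving back the C2=C3 and C7=C8 alkenes. Four stereocentres disappear. The forward step needs both alkenes to be attacked on the α-face.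

12 to 11: the ketal is returned to the C13 ketone. The carbonyl has to be hidden from the hydride of the later opening.

11 to 9 (through 10): the C11–C12 bond and the C9–H bond are cut. The whole C12–C13–C16 unit comes from a three-carbon α-bromo ketone and C9–H from a borane. The forward step needs hydroboration of the exocyclic alkene only, from the α-face.

9 to 8: the C9=C11 bond is traded for the C9 carbonyl. The forward step is methylenation of a hindered, conjugated ketone.

8 to 5 (through 7 and 6): the two C6–H bonds are traded for a C6=N bond. The surplus oxygen of the cycloadduct is deleted. The forward step needs a reduction that transposes the alkene and a return of that alkene into conjugation with C9.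

5 to 4: the C6=N bond is cut back to the carbonyl. The forward step needs condensation at C6 only.

4 to 3: the C5–H bond is re-formed on the other face. The forward step needs kinetic protonation of the C5=C6 enolate from the α-face.

3 to 1 and 2: the C1–C10 and C4–C5 bonds are cut. Both rings fall back to two commercial, achiral compounds. The forward step needs a chiral Lewis acid to choose the enantioface and a sluggish diene to react.

## Other disconnections considered

Alternative 1:
- Cut and key step: the C11=C12 bond of a didehydro ring C. The diene A1 has a vinyl group on C9 and a vinyl epoxide on the C8 ether arm. A second-generation Hoveyda–Grubbs catalyst, (H2IMes)Cl2Ru=CH(C6H4-2-OiPr), would close it to A2. Saturation of the new cis-alkene would finish the target.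
- In its favour: the epoxide configuration is set by reagent control on a small allylic alcohol before ring closure, and the metathesis forms a disubstituted alkene. On both points it is the better plan, since the chosen route relies on ring C conformation in step 17 and on a harder metathesis in step 14.
- Against it: the hindered C8 alkoxide must be alkylated with an epoxide-bearing electrophile, the vinyl epoxide must survive a ruthenium carbene, and the final reduction must spare bromide and epoxide.
- Comparison: it changes only the ending and is silent on the decalin, so it could be grafted onto the chosen route from 9. The step count would be about equal.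

Alternative 2:
- Cut and key step: the C8–C9 bond of ring B and the lactone C12–O bond. SmI2 would reduce the C8 methyl ketone of the monocyclic keto enoate A3 to a ketyl. This adds 6-exo to the enoate β-carbon (C9), and the alkoxide closes the lactone to give A4.
- In its favour: one step makes ring B, C8 and C9 with the oxygen already on C8, and nothing has to be deoxygenated afterwards. In this it is better than the chosen route, which spends steps 2–4 on C5 and C6. It is equal at C3, since A4 and 15 carry the same 3α-silyloxy group.
- Against it: A3 must be made as one enantiomer with C3, C5 and the quaternary C10 already set, which moves the hard part into ring A. The 8α-O/9α-H outcome rests on a chair-like radical transition state. A4 still lacks C13–C16.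
- Comparison: a substrate-controlled radical-anion closure stands against a catalyst-controlled pericyclic one. Counting the fragment synthesis, it is likely to be longer.

Alternative 3:
- Cut and key step: the C9–C10 bond. Pd2(dba)3 with a chiral phosphoramidite would ionise the allylic carbonate of phenol A5. The para carbon (C10) attacks the inner allyl terminus, closing ring B and giving the dienone A6.
- In its favour: the quaternary centre is made by asymmetric catalysis from a flat precursor, and oxygen already sits at C3 and C8. That oxidation pattern is better than the one in 3, which has oxygen at the unwanted C6 and none at C3.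
- Against it: C4 has only one methyl, so the second methyl and C5 must be set later. The C8 methyl and 8α-oxygen must come from a ketone whose facial preference for methyl addition is the wrong one. The C9/C10 relationship depends on the ligand alone.
- Comparison: both plans start with a catalytic asymmetric step on a flat six-membered ring, so they are equal in principle. The chosen plan delivers all four decalin methyls at once and should need fewer steps after the key step.

Key step: step 1

Assumption: the catalyst antipode that gives C10 as in 22 is taken to be the one from (R)-α,α-diphenylprolinol, as the accepted pre-transition-state model predicts. If the adduct proved antipodal, the (S)-derived salt would be used with no other change.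

## Route

Step 1
Reactants: 1 2,6-dimethyl-1,4-benzoquinone; 2 4-methylpenta-1,3-diene
Product: 3 cis-fused 11,12,13,14,15,16-hexanorlabda-2,7-diene-6,9-dione (5β-H, 10β-CH3)
Conditions: (R)-o-tolyl oxazaborolidine from (R)-α,α-diphenylprolinol, activated with Tf2NH (20 mol %); 2 (5 equiv), CH2Cl2, −78 → −40 °C
Reagents that add atoms: none
Why: The protonated oxazaborolidine binds the C6 carbonyl of 1 (the less hindered oxygen, between two CH groups) with the neighbouring C5–H held against the catalyst oxygen, so the C5=C10 bond is activated and one of its faces lies over a catalyst aryl group. 2 then adds from the open face in a concerted, asynchronous Diels–Alder reaction; the closest known reactions are oxazaborolidinium-catalysed cycloadditions of alkylated benzoquinones with simple 1,3-dienes. Ring A closes as a cyclohexene by the [4+2] addition itself, with both new bonds (C1–C10 and C4–C5) on the same face of the quinone, which makes the fusion cis. C10 is set by the catalyst through the choice of quinone enantioface; C5 follows from the suprafacial addition and is inverted in step 2. The unsubstituted diene terminus, which has the larger HOMO coefficient, bonds to C10 (the β-carbon of the coordinated enone) and the dimethylated terminus to the unsubstituted C5, so electronic and steric preferences agree. The two C=C bonds of 1 are equivalent by symmetry and the diene termini carry no stereocentres, so site and endo/exo selectivity do not arise. What the step needs is reactivity from a diene whose cis-methyl disfavours the s-cis form; the excess of 2, the low temperature and the weakly coordinating triflimide are chosen to favour cycloaddition over cationic oligomerisation.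

Step 2
Reactants: 3 cis-fused enedione
Product: 4 trans-fused 11,12,13,14,15,16-hexanorlabda-2,7-diene-6,9-dione (5α-H, 10β-CH3)
Conditions: KN(SiMe3)2 (1.05 equiv), THF, −78 °C (3 added to the base); AcOH, −78 °C
Reagents that add atoms: none
Why: Enolisation and kinetic protonation: C5–H is the only hydrogen α to either carbonyl, and the planar C5=C6 enolate should take its proton on the α-face, away from the angular C10 methyl (the facial bias seen in additions to 5-ene steroids). This gives the trans fusion without depending on where the cis/trans equilibrium lies.

Step 3
Reactants: 4 trans-fused enedione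
Product: 5 C6 mono-(p-toluenesulfonyl)hydrazone of 4
Conditions: TsNHNH2 (1.05 equiv), MeOH, 23 °C, no added acid
Reagents that add atoms: p-toluenesulfonyl hydrazide, Cc1ccc(cc1)S(=O)(=O)NN
Why: Hydrazone formation should occur only at C6, because the C9 carbonyl is flanked by the quaternary C10 and the methyl-bearing C8 and a C9 hydrazone would be strained on either side. Neutral conditions keep C5 from re-equilibrating.

Step 4
Reactants: 5 C6 tosylhydrazone
Product: 8 11,12,13,14,15,16-hexanorlabda-2,7-dien-9-one (5α-H), via allylic diazene 6 (not isolated), via deconjugated ketone 7 (not isolated)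
Conditions: catecholborane (1.2 equiv), CHCl3, 0 °C; NaOAc·3H2O, 60 °C; then DBU (0.3 equiv), 23 °C
Reagents that add atoms: none
Why: Reduction of a conjugated tosylhydrazone with alkene transposition: hydride adds to C6, loss of sulfinate gives diazene 6, and its retro-ene loss of N2 moves the alkene to C6=C7 and puts H on C8 (7). DBU then brings the alkene back into conjugation with the C9 ketone. After this step C5 is no longer next to a carbonyl and is fixed.

Step 5
Reactants: 8 enone
Product: 9 12,13,14,15,16-pentanorlabda-2,7,9(11)-triene
Conditions: Ph3PCH3Br, KOtBu, toluene, 90 °C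
Reagents that add atoms: methyltriphenylphosphonium bromide, C[P+](c1ccccc1)(c1ccccc1)c1ccccc1.[Br-]
Why: Wittig methylenation under forcing conditions used for hindered ketones; any γ-deprotonation by the ylide is reversible, so the ketone is still consumed by olefination.

Step 6
Reactants: 9 triene
Product: 11 14,15-dinorlabda-2,7-dien-13-one (9α-H), via B-alkyl borane 10 (not isolated)
Conditions: 9-BBN (1.05 equiv), THF, 0 → 50 °C; then bromoacetone, potassium 2,6-di-tert-butylphenoxide, THF, 0 °C
Reagents that add atoms: bromoacetone, CC(=O)CBr
Why: Hydroboration followed by α-alkylation of an α-bromo ketone with a B-alkyl-9-BBN (boron ate complex, 1,2-shift of the alkyl group with loss of bromide, protonolysis). 9-BBN should add only to the terminal C11 of the exocyclic alkene and deliver H to C9 on the α-face, opposite the axial C10 methyl. The migration forms C11–C12 and leaves the methyl ketone.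

Step 7
Reactants: 11 methyl ketone
Product: 12 13,13-(ethylenedioxy)-14,15-dinorlabda-2,7-diene
Conditions: (Me3SiOCH2)2, Me3SiOTf (5 mol %), CH2Cl2, −78 °C
Reagents that add atoms: 1,2-bis(trimethylsilyloxy)ethane, C[Si](C)(C)OCCO[Si](C)(C)C
Why: Ketalisation under aprotic low-temperature conditions, chosen so that the 7-ene is neither protonated nor trapped by the ketone oxygen. The ketal hides C13 from the hydride of step 9.

Step 8
Reactants: 12 ketal diene
Product: 13 2α,3α:7α,8α-diepoxy-13,13-(ethylenedioxy)-14,15-dinorlabdane
Conditions: mCPBA (2.5 equiv), NaHCO3, CH2Cl2, 0 °C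
Reagents that add atoms: 3-chloroperbenzoic acid, OOC(=O)c1cccc(Cl)c1
Why: Peracid epoxidation of both ring alkenes; each should be attacked on the α-face because the β-face is screened by the axial C10 methyl (and by the 4β-methyl for the 2-ene), as is usual for 2-enes and 7-enes of 10β-methyl trans-decalins.

Step 9
Reactants: 13 bis-epoxide
Product: 14 13,13-(ethylenedioxy)-14,15-dinorlabdane-3α,8α-diol
Conditions: LiAlH4, THF, 65 °C
Reagents that add atoms: none
Why: Hydride opening of epoxides: the ring A oxirane should open diaxially by attack at C2 (Fürst–Plattner rule, C3 being neopentyl), leaving the axial 3α-ol. The trisubstituted ring B oxirane should open at the less substituted C7, leaving the tertiary 8α-ol.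

Step 10
Reactants: 14 diol
Product: 15 3α-(tert-butyldimethylsilyloxy)-13,13-(ethylenedioxy)-14,15-dinorlabdan-8α-ol
Conditions: tBuMe2SiOTf (1.1 equiv), 2,6-lutidine, CH2Cl2, −78 °C
Reagents that add atoms: tert-butyldimethylsilyl triflate, CC(C)(C)[Si](C)(C)OS(=O)(=O)C(F)(F)F
Why: Silyl ether formation; at low temperature the secondary hydroxyl should react and the tertiary C8 hydroxyl and the ketal should not.

Step 11
Reactants: 15 silyl ether ketal
Product: 16 3α-(tert-butyldimethylsilyloxy)-8α-hydroxy-14,15-dinorlabdan-13-one
Conditions: PPTS, acetone/H2O, 50 °C
Reagents that add atoms: water, O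
Why: Mild acid hydrolysis of the ketal; the hindered silyl ether and the tertiary alcohol should survive, and the weak acid avoids dehydration to the cyclic enol ether.

Step 12
Reactants: 16 hydroxy ketone
Product: 17 3α-(tert-butyldimethylsilyloxy)-14,15-dinorlabd-13(16)-en-8α-ol
Conditions: Ph3PCH3Br, KOtBu (3 equiv each), THF, 0 → 23 °C
Reagents that add atoms: methyltriphenylphosphonium bromide, C[P+](c1ccccc1)(c1ccccc1)c1ccccc1.[Br-]
Why: Wittig methylenation of an unhindered methyl ketone; the excess ylide covers the free tertiary hydroxyl, whose alkoxide adds to the ketone only reversibly.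

Step 13
Reactants: 17 hydroxy alkene
Product: 18 8α-allyloxy-3α-(tert-butyldimethylsilyloxy)-14,15-dinorlabd-13(16)-ene
Conditions: KH, 18-crown-6 (cat.), allyl bromide, THF, 0 → 23 °C
Reagents that add atoms: allyl bromide, C=CCBr
Why: Williamson etherification of the tertiary potassium alkoxide with a reactive allylic halide; the only other hydroxyl is silylated.

Step 14
Reactants: 18 allyl ether
Product: 19 3α-(tert-butyldimethylsilyloxy)-8α,15-epoxylabd-13Z-ene
Conditions: second-generation Grubbs catalyst, (H2IMes)(PCy3)Cl2Ru=CHPh (10 mol %), toluene (2 mM), 80 °C
Reagents that add atoms: none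
Why: Ring-closing metathesis with loss of ethylene; the O-allyl group on C8 and the chain on C9 are both equatorial and gauche on the rigid decalin, which holds the two alkenes close. The eight-membered ring enforces the Z geometry.

Step 15
Reactants: 19 silyl ether
Product: 20 8α,15-epoxylabd-13Z-en-3α-ol
Conditions: Bu4NF, THF, 60 °C
Reagents that add atoms: none
Why: Fluoride desilylation; the ether and the alkene of ring C are inert to fluoride.

Step 16
Reactants: 20 3α-ol
Product: 21 3β-bromo-8α,15-epoxylabd-13Z-ene
Conditions: CBr4, PPh3, CH2Cl2, 0 → 40 °C
Reagents that add atoms: carbon tetrabromide, BrC(Br)(Br)Br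
Why: Appel reaction: bromide displaces the alkoxyphosphonium group of the axial 3α-alcohol from the β-side with inversion, giving the equatorial 3β-bromide. The near-neutral medium limits elimination and ionisation.

Step 17
Reactants: 21 bromo alkene
Product: 22 3β-bromo-8α,15:13,14-diepoxylabdane with 13R,14S configuration (CNP0311742.2)
Conditions: mCPBA, NaHCO3, CH2Cl2, 0 °C
Reagents that add atoms: 3-chloroperbenzoic acid, OOC(=O)c1cccc(Cl)c1
Why: Peracid epoxidation under conformational control: in the expected conformer of ring C (C15 anti to the axial C8 methyl, C12 anti to C10) the C13=C14 bond hangs below C8–C9 with its inner face against H-9α. The peracid should therefore add to the outer face, which corresponds to the 13R,14S epoxide; the buffer protects the product.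

## Compound list

1 | 2,6-dimethyl-1,4-benzoquinone | CC1=CC(=O)C=C(C)C1=O | starting material
2 | 4-methylpenta-1,3-diene | CC(C)=CC=C | starting material
3 | cis-fused 11,12,13,14,15,16-hexanorlabda-2,7-diene-6,9-dione (5β-H, 10β-CH3) | CC1(C)C=CC[C@]2(C)C(=O)C(C)=CC(=O)[C@H]12 | intermediate
4 | trans-fused 11,12,13,14,15,16-hexanorlabda-2,7-diene-6,9-dione (5α-H, 10β-CH3) | CC1(C)C=CC[C@]2(C)C(=O)C(C)=CC(=O)[C@@H]12 | intermediate
5 | C6 mono-(p-toluenesulfonyl)hydrazone of 4 | CC1(C)C=CC[C@]2(C)C(=O)C(C)=CC(=NNS(=O)(=O)c3ccc(C)cc3)[C@@H]12 | intermediate
6 | allylic diazene: 6-diazenyl-hexanorlabda-2,7-dien-9-one (C6 not defined) | CC1(C)C=CC[C@]2(C)C(=O)C(C)=CC(N=N)[C@@H]12 | intermediate (not isolated)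
7 | deconjugated ketone: hexanorlabda-2,6-dien-9-one (C8 epimers) | CC1(C)C=CC[C@]2(C)C(=O)C(C)C=C[C@@H]12 | intermediate (not isolated)
8 | 11,12,13,14,15,16-hexanorlabda-2,7-dien-9-one (5α-H) | CC1(C)C=CC[C@]2(C)C(=O)C(C)=CC[C@@H]12 | intermediate
9 | 12,13,14,15,16-pentanorlabda-2,7,9(11)-triene | CC1(C)C=CC[C@]2(C)C(=C)C(C)=CC[C@@H]12 | intermediate
10 | B-(12,13,14,15,16-pentanorlabda-2,7-dien-11-yl)-9-borabicyclo[3.3.1]nonane (9α-H) | CC1(C)C=CC[C@]2(C)[C@@H](CB3C4CCCC3CCC4)C(C)=CC[C@@H]12 | intermediate (not isolated)
11 | 14,15-dinorlabda-2,7-dien-13-one (9α-H) | CC1(C)C=CC[C@]2(C)[C@@H](CCC(C)=O)C(C)=CC[C@@H]12 | intermediate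
12 | 13,13-(ethylenedioxy)-14,15-dinorlabda-2,7-diene | CC1(C)C=CC[C@]2(C)[C@@H](CCC3(C)OCCO3)C(C)=CC[C@@H]12 | intermediate
13 | 2α,3α:7α,8α-diepoxy-13,13-(ethylenedioxy)-14,15-dinorlabdane | CC1(C)[C@@H]3O[C@@H]3C[C@]2(C)[C@@H](CCC4(C)OCCO4)[C@]5(C)O[C@@H]5C[C@@H]12 | intermediate
14 | 13,13-(ethylenedioxy)-14,15-dinorlabdane-3α,8α-diol | CC1(C)[C@H](O)CC[C@]2(C)[C@@H](CCC3(C)OCCO3)[C@](C)(O)CC[C@@H]12 | intermediate
15 | 3α-(tert-butyldimethylsilyloxy)-13,13-(ethylenedioxy)-14,15-dinorlabdan-8α-ol | CC1(C)[C@H](O[Si](C)(C)C(C)(C)C)CC[C@]2(C)[C@@H](CCC3(C)OCCO3)[C@](C)(O)CC[C@@H]12 | intermediate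
16 | 3α-(tert-butyldimethylsilyloxy)-8α-hydroxy-14,15-dinorlabdan-13-one | CC1(C)[C@H](O[Si](C)(C)C(C)(C)C)CC[C@]2(C)[C@@H](CCC(C)=O)[C@](C)(O)CC[C@@H]12 | intermediate
17 | 3α-(tert-butyldimethylsilyloxy)-14,15-dinorlabd-13(16)-en-8α-ol | CC1(C)[C@H](O[Si](C)(C)C(C)(C)C)CC[C@]2(C)[C@@H](CCC(C)=C)[C@](C)(O)CC[C@@H]12 | intermediate
18 | 8α-allyloxy-3α-(tert-butyldimethylsilyloxy)-14,15-dinorlabd-13(16)-ene | CC1(C)[C@H](O[Si](C)(C)C(C)(C)C)CC[C@]2(C)[C@@H](CCC(C)=C)[C@](C)(OCC=C)CC[C@@H]12 | intermediate
19 | 3α-(tert-butyldimethylsilyloxy)-8α,15-epoxylabd-13Z-ene | CC1(C)[C@H](O[Si](C)(C)C(C)(C)C)CC[C@]2(C)[C@H]3CC/C(C)=C\CO[C@]3(C)CC[C@@H]12 | intermediate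
20 | 8α,15-epoxylabd-13Z-en-3α-ol | CC1(C)[C@H](O)CC[C@]2(C)[C@H]3CC/C(C)=C\CO[C@]3(C)CC[C@@H]12 | intermediate
21 | 3β-bromo-8α,15-epoxylabd-13Z-ene | CC1(C)[C@@H](Br)CC[C@]2(C)[C@H]3CC/C(C)=C\CO[C@]3(C)CC[C@@H]12 | intermediate
22 | 3β-bromo-8α,15:13,14-diepoxylabdane, (13R,14S) (CNP0311742.2) | CC1(C)[C@@H](Br)CC[C@]2(C)[C@H]3CC[C@@]4(C)O[C@H]4CO[C@]3(C)CC[C@@H]12 | target

## Step count and least certain steps

Total: 17 steps. Longest linear sequence: 17 steps (1 and 2 to 22); the route is fully linear.

Step 1 (key step). The diene may fail to reach the s-cis form fast enough and may instead be protonated or alkylated by the cationic catalyst and oligomerise. Slow turnover would also let the uncatalysed pathway erode the enantiomeric purity. The fallback sets out from 1 and replaces the hydrocarbon diene by an activated one with the same carbon skeleton and the same regiochemical preference. Mesityl oxide is enolised kinetically (LiN(iPr)2, iPr3SiOTf) to 4-methyl-2-(triisopropylsilyloxy)penta-1,3-diene F1, a diene of the class for which this catalyst is best established. Cycloaddition with 1 under the conditions of step 1 would give the cis-fused adduct with a C2 silyl enol ether F2. CsF and PhNTf2 would convert it into the C2 enol triflate F3, and Pd(OAc)2, PPh3, Bu3N and HCO2H would reduce the triflate to the 2-ene. The sequence comes back to the route at 3.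

Step 2. Deprotonation may go partly to the γ-position (the C8 methyl) and not to C5, and the facial preference of the protonation may be modest. If the cis isomer is the more stable one, drift back during work-up or in step 3 is also possible. The fallback sets out from 3 and sets C5 by dissolving-metal reduction instead. Tf2O with 2,6-di-tert-butyl-4-methylpyridine would give the through-conjugated C6 dienyl triflate F4. Pd(OAc)2, PPh3, Bu3N and HCO2H would give hexanorlabda-2,5,7-trien-9-one F5. Li in NH3 with one equivalent of tBuOH should reduce the dienone in the 1,6-sense with axial protonation at C5 and kinetic protonation at C8, giving 7. DBU then gives 8, where the fallback rejoins the route; it bypasses 4, 5 and 6.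

Step 6. Migration of the hindered, β-branched alkyl group from boron to the α-bromo enolate may be slow, so that protodeboronation or simple consumption of bromoacetone by the base competes. The fallback sets out from 10 and builds the chain by carbonyl chemistry. Oxidation with NaBO3·4H2O would give pentanorlabda-2,7-dien-11-ol F6. Dess–Martin periodinane with NaHCO3 would give pentanorlabda-2,7-dien-11-al F7. Ph3P=CHC(O)CH3 would give 14,15-dinorlabda-2,7,11E-trien-13-one F8. Conjugate reduction with [(Ph3P)CuH]6 returns to the route at 11.

Step 14. The unhindered allyl ether may enter intermolecular metathesis while the 1,1-disubstituted alkene fails to engage, giving oligomers. Ruthenium hydride species may also shift the allyl double bond. The fallback sets out from 18 and forms the same C13=C14 bond by carbonyl coupling. Ozonolysis (O3, then Me2S) would cleave both alkenes to the keto aldehyde F9. Intramolecular McMurry coupling with low-valent titanium from TiCl3 and Zn–Cu in refluxing DME under slow addition closes ring C. It returns to the route at 19.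

Step 16. The axial alkoxyphosphonium group has an anti-periplanar H-2β, so E2 elimination to the 2-ene may outrun substitution at the neopentyl carbon, and any ionisation would trigger a methyl shift. The fallback sets out from 20 and separates activation from displacement. ClCH2SO2Cl and pyridine would give the 3α-chloromethanesulfonate F10, a small leaving group suited to hindered centres. LiBr in DMPU then displaces it with inversion in a non-basic medium. It returns to the route at 21.

Step 17. Facial selectivity may be poor, or the wrong face may be attacked, if ring C populates a conformer other than the one assumed. The fallback sets out from 21 and reaches the epoxide on the face opposite to the one an electrophile attacks first. NBS in aqueous THF would give the bromohydrin F11 (bromine on C14, hydroxyl on C13, anti to each other). K2CO3 in MeOH then closes the oxirane with inversion at C14. It returns to the route at 22.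

## Further compounds

F1 | step 1 | 4-methyl-2-(triisopropylsilyloxy)penta-1,3-diene | C=C(O[Si](C(C)C)(C(C)C)C(C)C)C=C(C)C
F2 | step 1 | cis-fused adduct with a C2 triisopropylsilyl enol ether | CC1(C)C=C(O[Si](C(C)C)(C(C)C)C(C)C)C[C@]2(C)C(=O)C(C)=CC(=O)[C@H]12
F3 | step 1 | C2 enol triflate of the cis-fused adduct | CC1(C)C=C(OS(=O)(=O)C(F)(F)F)C[C@]2(C)C(=O)C(C)=CC(=O)[C@H]12
F4 | step 2 | C6 dienyl triflate (2,5,7-triene, C9 ketone) | CC1(C)C=CC[C@]2(C)C(=O)C(C)=CC(OS(=O)(=O)C(F)(F)F)=C12
F5 | step 2 | 11,12,13,14,15,16-hexanorlabda-2,5,7-trien-9-one | CC1(C)C=CC[C@]2(C)C(=O)C(C)=CC=C12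
F6 | step 6 | 12,13,14,15,16-pentanorlabda-2,7-dien-11-ol | CC1(C)C=CC[C@]2(C)[C@@H](CO)C(C)=CC[C@@H]12
F7 | step 6 | 12,13,14,15,16-pentanorlabda-2,7-dien-11-al | CC1(C)C=CC[C@]2(C)[C@@H](C=O)C(C)=CC[C@@H]12
F8 | step 6 | 14,15-dinorlabda-2,7,11E-trien-13-one | CC1(C)C=CC[C@]2(C)[C@@H](/C=C/C(C)=O)C(C)=CC[C@@H]12
F9 | step 14 | keto aldehyde: 3α-(tert-butyldimethylsilyloxy)-8α-(2-oxoethoxy)-14,15-dinorlabdan-13-one | CC1(C)[C@H](O[Si](C)(C)C(C)(C)C)CC[C@]2(C)[C@@H](CCC(C)=O)[C@](C)(OCC=O)CC[C@@H]12
F10 | step 16 | 8α,15-epoxylabd-13Z-en-3α-yl chloromethanesulfonate | CC1(C)[C@H](OS(=O)(=O)CCl)CC[C@]2(C)[C@H]3CC/C(C)=C\CO[C@]3(C)CC[C@@H]12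
F11 | step 17 | bromohydrin: 3β,14-dibromo-8α,15-epoxylabdan-13-ol | CC1(C)[C@@H](Br)CC[C@]2(C)[C@H]3CC[C@@](C)(O)[C@H](Br)CO[C@]3(C)CC[C@@H]12
A1 | alternative 1 | metathesis precursor: 3β-bromo decalin with C9 vinyl and C8 vinyl-epoxide ether arm | CC1(C)[C@@H](Br)CC[C@]2(C)[C@@H](C=C)[C@](C)(OC[C@@H]3O[C@]3(C)C=C)CC[C@@H]12
A2 | alternative 1 | 11,12-didehydro target (epoxy oxocene) | CC1(C)[C@@H](Br)CC[C@]2(C)[C@H]3/C=C\[C@@]4(C)O[C@H]4CO[C@]3(C)CC[C@@H]12
A3 | alternative 2 | monocyclic keto enoate (ring A with C8 methyl ketone chain and C9–C12 enoate) | CC1(C)[C@H](O[Si](C)(C)C(C)(C)C)CC[C@](C)(/C=C/C(=O)OC)[C@H]1CCC(C)=O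
A4 | alternative 2 | 3α-(tert-butyldimethylsilyloxy)sclareolide | CC1(C)[C@H](O[Si](C)(C)C(C)(C)C)CC[C@]2(C)[C@H]3CC(=O)O[C@]3(C)CC[C@@H]12
A5 | alternative 3 | phenol with ketal-bearing allylic carbonate tether | Cc1ccc(O)c(C)c1CCC1(OCCO1)/C=C/COC(=O)OC
A6 | alternative 3 | bicyclic 2,5-cyclohexadienone with C9 vinyl and C8 dioxolane | O=C1C=C[C@]2(C)[C@@H](C=C)C3(OCCO3)CCC2=C1C
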